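The synthesis rests on cutting the central 3-alkyl-5,6-dihydro-2H-pyran-2-one ring (O1, C2, C3=C4, C5, C6) at O1–C2 and C5–C6. Because the terpenoid tail sits on C3 and the γ-butyrolactone ring on C6, this cut splits the molecule into a tail diene and a lactone aldehyde. One chromium(III)-catalysed asymmetric oxa-[4+2] cycloaddition forms both bonds, closes the six-membered ring, places the alkene at C3=C4 and sets C6 as R. Its precursors are a (1E)-1-methoxybuta-1,3-diene bearing the complete C16 tail on C2 and (R)-5-oxooxolane-3-carbaldehyde, whose stereocentre comes from resolved paraconic acid. Acetal hydrolysis and lactol oxidation then deliver the lactone.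

Key step: step 11

Assumption 1: the enantiomer of 1-phenylethylamine is chosen so that its less soluble salt with paraconic acid contains the (R)-(+)-acid.
Assumption 2: the catalyst built on (1R,2S)-1-aminoindan-2-ol is taken to open the aldehyde face that gives 6R, by analogy with its behaviour towards simple aliphatic aldehydes and 1-methoxybutadiene. Otherwise its (1S,2R) antipode is used.

Step 1
Reactants: 1 dihydro-β-ionone; 2 triethyl phosphonoacetate
Product: 3 ethyl (2E)-3-methyl-5-(2,6,6-trimethylcyclohex-1-en-1-yl)pent-2-enoate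
Conditions: NaH, THF, 0 → 50 °C; chromatography to remove the minor 2Z isomer
Reagents that add atoms: triethyl phosphonoacetate (2), CCOC(=O)CP(=O)(OCC)OCC
Why: The Horner–Wadsworth–Emmons olefination of a methyl ketone with a stabilised phosphonate anion favours the E-enoate (ester anti to the longer CH2CH2 branch), and removing the minor geometric isomer here fixes the only stereodefined alkene of the tail.

Step 2
Reactants: 3 ethyl (2E)-3-methyl-5-(2,6,6-trimethylcyclohex-1-en-1-yl)pent-2-enoate
Product: 4 (2E)-3-methyl-5-(2,6,6-trimethylcyclohex-1-en-1-yl)pent-2-en-1-ol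
Conditions: DIBAL-H (2.3 equiv), CH2Cl2, −78 → 0 °C; aq Rochelle salt
Reagents that add atoms: none
Why: The 1,2-reduction of an α,β-unsaturated ester with DIBAL-H stops cleanly at the allylic alcohol and leaves both alkenes and the E geometry untouched.

Step 3
Reactants: 4 (2E)-3-methyl-5-(2,6,6-trimethylcyclohex-1-en-1-yl)pent-2-en-1-ol
Product: 5 2-[(3E)-5-bromo-3-methylpent-3-en-1-yl]-1,3,3-trimethylcyclohex-1-ene
Conditions: PBr3 (0.4 equiv), Et2O, −10 → 0 °C; cold aq NaHCO3 wash; used crude
Reagents that add atoms: phosphorus tribromide, BrP(Br)Br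
Why: Bromination of a primary prenyl-type allylic alcohol with PBr3 at low temperature is a standard SN2-type substitution that should proceed without allylic transposition or loss of the E geometry.

Step 4
Reactants: 5 2-[(3E)-5-bromo-3-methylpent-3-en-1-yl]-1,3,3-trimethylcyclohex-1-ene; 6 N-methoxy-N-methylacetamide
Product: 7 (4E)-N-methoxy-N,5-dimethyl-7-(2,6,6-trimethylcyclohex-1-en-1-yl)hept-4-enamide
Conditions: 6, LDA, THF, −78 °C; then 5, −78 → −20 °C
Reagents that add atoms: N-methoxy-N-methylacetamide (6), CC(=O)N(C)OC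
Why: In this enolate alkylation the small lithium enolate of the acetamide displaces the reactive primary allylic bromide by SN2 at low temperature, which adds the two missing carbons and installs the acyl-transfer group in one operation.

Step 5
Reactants: 7 (4E)-N-methoxy-N,5-dimethyl-7-(2,6,6-trimethylcyclohex-1-en-1-yl)hept-4-enamide; 8 vinylmagnesium bromide
Product: 10 (6E)-7-methyl-9-(2,6,6-trimethylcyclohex-1-en-1-yl)nona-1,6-dien-3-one, via bromomagnesium tetrahedral adduct 9 (not isolated)
Conditions: 8 (1.5 equiv), THF, −78 → 0 °C; inverse quench into cold 1 M HCl; trace BHT; used promptly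
Reagents that add atoms: vinylmagnesium bromide (8), C=C[Mg]Br
Why: In the Weinreb ketone synthesis the chelated adduct 9 survives until the quench, so only one vinyl group enters, and the inverse acidic quench protonates the released N,O-dimethylhydroxylamine before it can add to the new enone.

Step 6
Reactants: 10 (6E)-7-methyl-9-(2,6,6-trimethylcyclohex-1-en-1-yl)nona-1,6-dien-3-one; 11 (methoxymethyl)triphenylphosphonium chloride
Product: 12 (1E)-1-methoxy-2-[(3E)-4-methyl-6-(2,6,6-trimethylcyclohex-1-en-1-yl)hex-3-en-1-yl]buta-1,3-diene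
Conditions: 11 (1.5 equiv), NaHMDS (1.4 equiv), THF, 0 °C; then 10, −78 → 0 °C; Et3N-deactivated SiO2
Reagents that add atoms: (methoxymethyl)triphenylphosphonium chloride (11), COC[P+](c1ccccc1)(c1ccccc1)c1ccccc1.[Cl-]
Why: In the Wittig methoxymethylenation the reactive ylide attacks the enone carbonyl rather than the β-carbon and should give the dienyl ether as a C1=C2 geometric mixture, which may be enriched or carried on as such because only the 1E isomer 12 is productive in step 11.

Step 7
Reactants: 13 racemic paraconic acid (5-oxooxolane-3-carboxylic acid); 14 1-phenylethylamine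
Product: 15 1-phenylethylammonium (3R)-5-oxooxolane-3-carboxylate
Conditions: 14 (1.0 equiv, the enantiomer that crystallises with the (R)-acid), EtOH, warm → rt; salt recrystallised from EtOH
Reagents that add atoms: 1-phenylethylamine (14), CC(N)c1ccccc1
Why: This classical resolution through diastereomeric salts relies on their different solubility, so repeated crystallisation should deliver the salt of the (R)-acid, the source of the butyrolactone stereocentre.

Step 8
Reactants: 15 1-phenylethylammonium (3R)-5-oxooxolane-3-carboxylate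
Product: 16 (R)-paraconic acid [(3R)-5-oxooxolane-3-carboxylic acid]
Conditions: sulfonic acid cation-exchange resin (H+ form), H2O, rt; evaporation
Reagents that add atoms: none
Why: Simple ion exchange holds the amine on the resin and releases the very water-soluble acid without base or extraction, so the lactone and the stereocentre are not touched.

Step 9
Reactants: 16 (R)-paraconic acid
Product: 17 (4S)-4-(hydroxymethyl)oxolan-2-one
Conditions: BH3·SMe2 (1.2 equiv), THF, 0 °C → rt; MeOH quench, co-evaporation with MeOH (no aqueous acid or base)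
Reagents that add atoms: none
Why: Borane reduces a free carboxylic acid through its acyloxyborane much faster than a lactone, the stereocentre is untouched (R becomes S only through CIP priorities), and the non-aqueous quench avoids the acyl shift between the two CH2O arms that would racemise 17.

Step 10
Reactants: 17 (4S)-4-(hydroxymethyl)oxolan-2-one
Product: 18 (3R)-5-oxooxolane-3-carbaldehyde
Conditions: Dess–Martin periodinane (1.1 equiv), CH2Cl2, 0 °C → rt; Et2O, short SiO2 pad; toluene azeotrope; used at once
Reagents that add atoms: none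
Why: The Dess–Martin oxidation runs without added base at or below room temperature and stops at the aldehyde, so the α-centre, which could epimerise or expel the lactone carboxylate by E1cB, should survive if the crude aldehyde is used immediately.

Step 11
Reactants: 12 (1E)-1-methoxy-2-[(3E)-4-methyl-6-(2,6,6-trimethylcyclohex-1-en-1-yl)hex-3-en-1-yl]buta-1,3-diene; 18 (3R)-5-oxooxolane-3-carbaldehyde
Product: 19 (2S,6R)-2-methoxy-3-[(3E)-4-methyl-6-(2,6,6-trimethylcyclohex-1-en-1-yl)hex-3-en-1-yl]-6-[(3R)-5-oxooxolan-3-yl]-5,6-dihydro-2H-pyran (2,6-cis)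
Conditions: Cr(III)Cl complex of the tridentate Schiff base from (1R,2S)-1-aminoindan-2-ol and 3-(1-adamantyl)-2-hydroxy-5-methylbenzaldehyde (10 mol %), powdered 4 Å MS, minimum EtOAc, rt, 24–48 h; 18 in slight excess
Reagents that add atoms: none
Why: The Cr(III) centre binds the formyl oxygen of 18 and the s-cis conformer of 12 adds in a concerted but asynchronous endo [4+2] cycloaddition, its unsubstituted C4 terminus bonding to the carbonyl carbon (C5–C6) and its methoxy-bearing C1 to the carbonyl oxygen (O1–C2). The closest known reaction type is the hetero-Diels–Alder reaction of 1-alkoxybutadienes with unactivated aliphatic aldehydes under tridentate Schiff-base chromium(III) catalysis, applied here to a 2-alkyl diene and an α-branched aldehyde. The one new ring, the 5,6-dihydro-2H-pyran, closes by intermolecular cycloaddition in which both ring bonds arise in the same event, so no separate cyclisation mode has to compete. C6 is controlled by the catalyst, which leaves one aldehyde face open (6R expected with the (1R,2S) ligand), while the resident α-centre, flanked by two CH2 arms of similar size, should exert only a weak bias of its own, and C2 follows from the endo approach and the 1E geometry (2,6-cis, 2S) and is erased in step 13. Regioselectivity is secured by the methoxy donor, which polarises the diene towards C4, and chemoselectivity follows because only the aldehyde is a competent heterodienophile (lactone C=O and isolated tail alkenes are inert) and the 1Z diene cannot reach a planar s-cis form. The medium is neutral and anhydrous, which protects the enol ether and the epimerisable, β-acyloxy-substituted α-centre of 18.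

Step 12
Reactants: 19 (2S,6R)-2-methoxy-3-[tail]-6-[(3R)-5-oxooxolan-3-yl]-5,6-dihydro-2H-pyran
Product: 20 (6R)-3-[(3E)-4-methyl-6-(2,6,6-trimethylcyclohex-1-en-1-yl)hex-3-en-1-yl]-6-[(3R)-5-oxooxolan-3-yl]-5,6-dihydro-2H-pyran-2-ol (anomeric mixture)
Conditions: 0.5 M aq HCl–THF (1:4), 0 °C → rt, short contact; neutral work-up
Reagents that add atoms: water, O
Why: In this acid-catalysed acetal hydrolysis the allylic oxocarbenium ion forms under very mild aqueous acid and is trapped by water, conditions that leave the γ-lactone, the tri- and tetrasubstituted alkenes and C6 untouched.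

Step 13
Reactants: 20 (6R)-3-[tail]-6-[(3R)-5-oxooxolan-3-yl]-5,6-dihydro-2H-pyran-2-ol
Product: 21 (6R)-3-[(3E)-4-methyl-6-(2,6,6-trimethylcyclohex-1-en-1-yl)hex-3-en-1-yl]-6-[(3R)-5-oxooxolan-3-yl]-5,6-dihydro-2H-pyran-2-one (target)
Conditions: activated MnO2 (15 equiv), CH2Cl2, rt
Reagents that add atoms: none
Why: The oxidation of an allylic lactol with activated MnO2 is neutral and selective for the allylic hemiacetal C–H, removes the C2 stereocentre and gives the conjugated δ-lactone without affecting C6, the lactone centre or the isolated alkenes.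

Compound list
1 | dihydro-β-ionone | CC1=C(CCC(C)=O)C(C)(C)CCC1 | starting material
2 | triethyl phosphonoacetate | CCOC(=O)CP(=O)(OCC)OCC | starting material
3 | ethyl (2E)-3-methyl-5-(2,6,6-trimethylcyclohex-1-en-1-yl)pent-2-enoate | CCOC(=O)/C=C(C)/CCC1=C(C)CCCC1(C)C | intermediate
4 | (2E)-3-methyl-5-(2,6,6-trimethylcyclohex-1-en-1-yl)pent-2-en-1-ol | OC/C=C(C)/CCC1=C(C)CCCC1(C)C | intermediate
5 | 2-[(3E)-5-bromo-3-methylpent-3-en-1-yl]-1,3,3-trimethylcyclohex-1-ene | BrC/C=C(C)/CCC1=C(C)CCCC1(C)C | intermediate
6 | N-methoxy-N-methylacetamide | CC(=O)N(C)OC | starting material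
7 | (4E)-N-methoxy-N,5-dimethyl-7-(2,6,6-trimethylcyclohex-1-en-1-yl)hept-4-enamide | CON(C)C(=O)CC/C=C(C)/CCC1=C(C)CCCC1(C)C | intermediate
8 | vinylmagnesium bromide | C=C[Mg]Br | starting material
9 | bromomagnesium tetrahedral adduct of 7 and 8 (not isolated) | C=CC(O[Mg]Br)(N(C)OC)CC/C=C(C)/CCC1=C(C)CCCC1(C)C | intermediate
10 | (6E)-7-methyl-9-(2,6,6-trimethylcyclohex-1-en-1-yl)nona-1,6-dien-3-one | C=CC(=O)CC/C=C(C)/CCC1=C(C)CCCC1(C)C | intermediate
11 | (methoxymethyl)triphenylphosphonium chloride | COC[P+](c1ccccc1)(c1ccccc1)c1ccccc1.[Cl-] | starting material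
12 | (1E)-1-methoxy-2-[(3E)-4-methyl-6-(2,6,6-trimethylcyclohex-1-en-1-yl)hex-3-en-1-yl]buta-1,3-diene | CO/C=C(/C=C)CC/C=C(C)/CCC1=C(C)CCCC1(C)C | intermediate
13 | racemic paraconic acid | O=C1CC(CO1)C(=O)O | starting material
14 | 1-phenylethylamine (one enantiomer; hand of the amine not drawn, either free or in salt 15) | CC(N)c1ccccc1 | starting material
15 | 1-phenylethylammonium (3R)-5-oxooxolane-3-carboxylate | [O-]C(=O)[C@H]1COC(=O)C1.CC([NH3+])c1ccccc1 | intermediate
16 | (R)-paraconic acid | OC(=O)[C@H]1COC(=O)C1 | intermediate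
17 | (4S)-4-(hydroxymethyl)oxolan-2-one | OC[C@H]1COC(=O)C1 | intermediate
18 | (3R)-5-oxooxolane-3-carbaldehyde | O=C[C@H]1COC(=O)C1 | intermediate
19 | (2S,6R)-2-methoxy-3-[(3E)-4-methyl-6-(2,6,6-trimethylcyclohex-1-en-1-yl)hex-3-en-1-yl]-6-[(3R)-5-oxooxolan-3-yl]-5,6-dihydro-2H-pyran | CO[C@H]1O[C@@H]([C@H]2COC(=O)C2)CC=C1CC/C=C(C)/CCC3=C(C)CCCC3(C)C | intermediate
20 | (6R)-3-[(3E)-4-methyl-6-(2,6,6-trimethylcyclohex-1-en-1-yl)hex-3-en-1-yl]-6-[(3R)-5-oxooxolan-3-yl]-5,6-dihydro-2H-pyran-2-ol | OC1O[C@@H]([C@H]2COC(=O)C2)CC=C1CC/C=C(C)/CCC3=C(C)CCCC3(C)C | intermediate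
21 | (6R)-3-[(3E)-4-methyl-6-(2,6,6-trimethylcyclohex-1-en-1-yl)hex-3-en-1-yl]-6-[(3R)-5-oxooxolan-3-yl]-5,6-dihydro-2H-pyran-2-one | CC1=C(CC/C(C)=C/CCC2=CC[C@H]([C@H]3COC(=O)C3)OC2=O)C(C)(C)CCC1 | target

Total step count: 13. Longest linear sequence: 9 steps (steps 1–6, then 11–13). The aldehyde branch (steps 7–10) runs in parallel.

Steps most likely to fail

Step 11. The cycloaddition of the bulky 2-alkyl diene may be slow. The fragile aldehyde could then epimerise, eliminate or oligomerise while it waits, and catalyst control of the aldehyde face may be incomplete. The fallback sets out from 18 and 4 and comes back at 21. It builds the ring first with a cheap diene used in large excess and attaches the tail afterwards by cross-coupling at C3.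
- Aldehyde 18 and commercial (E)-1-methoxybuta-1,3-diene (neat, excess) under the same catalyst class should give (2S,6R)-2-methoxy-6-[(3R)-5-oxooxolan-3-yl]-5,6-dihydro-2H-pyran F1.
- Dilute aqueous acid converts F1 into the lactol (6R)-6-[(3R)-5-oxooxolan-3-yl]-5,6-dihydro-2H-pyran-2-ol F2.
- MnO2 oxidises F2 to the parent lactone (6R)-6-[(3R)-5-oxooxolan-3-yl]-5,6-dihydro-2H-pyran-2-one F3.
- Addition of Br2 in CH2Cl2 gives the 3,4-dibromide (6R)-3,4-dibromo-6-[(3R)-5-oxooxolan-3-yl]oxan-2-one F4.
- Dehydrobromination with Et3N gives (6R)-3-bromo-6-[(3R)-5-oxooxolan-3-yl]-5,6-dihydro-2H-pyran-2-one F5.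
- In parallel, alcohol 4 is oxidised with MnO2 to (2E)-3-methyl-5-(2,6,6-trimethylcyclohex-1-en-1-yl)pent-2-enal F6.
- F6 is methylenated with Ph3P=CH2 to 1,3,3-trimethyl-2-[(3E)-3-methylhexa-3,5-dien-1-yl]cyclohex-1-ene F7.
- F7 is hydroborated at the terminal alkene with 9-BBN to 9-[(3E)-4-methyl-6-(2,6,6-trimethylcyclohex-1-en-1-yl)hex-3-en-1-yl]-9-borabicyclo[3.3.1]nonane F8.
- A B-alkyl Suzuki–Miyaura coupling of F8 with F5 [PdCl2(dppf), AsPh3, K3PO4, DMF–THF–H2O, rt] gives 21.

Step 6. Conjugate addition to the vinyl ketone or its anionic polymerisation may compete with olefination, and the C1=C2 geometric ratio may be unfavourable. The fallback sets out from 5 and comes back at 12. It avoids the vinyl ketone and creates the enol ether by elimination instead of olefination.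
- The kinetic lithium enolate of commercial 1,1-dimethoxypropan-2-one (LDA, THF, −78 °C) is allylated with 5 to give (5E)-1,1-dimethoxy-6-methyl-8-(2,6,6-trimethylcyclohex-1-en-1-yl)oct-5-en-2-one F9.
- Wittig ethylidenation (Ph3P=CHCH3) gives 2-[(3E)-7-(dimethoxymethyl)-3-methylnona-3,7-dien-1-yl]-1,3,3-trimethylcyclohex-1-ene F10. The geometry of its new alkene is irrelevant.
- TMSOTf/iPr2NEt then induces 1,4-elimination of one methoxy group. This passes through the s-trans allylic oxocarbenium ion, which should favour the 1E geometry of 12.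

Step 10. Configurational or constitutional integrity may be lost on the way to the aldehyde. The possible causes are acyl migration in the hydroxymethyl lactone, and epimerisation or β-elimination during oxidation and isolation. The fallback sets out from 16 and comes back at 18, bypassing 17.
- The acid is converted with EtSH/DCC (cat. DMAP, CH2Cl2, 0 °C) into S-ethyl (3R)-5-oxooxolane-3-carbothioate F11.
- F11 is reduced under neutral conditions by the Fukuyama reduction (Et3SiH, Pd/C, acetone, rt) directly to 18.

Further compounds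
F1 | step 11 | (2S,6R)-2-methoxy-6-[(3R)-5-oxooxolan-3-yl]-5,6-dihydro-2H-pyran | CO[C@H]1O[C@@H]([C@H]2COC(=O)C2)CC=C1
F2 | step 11 | (6R)-6-[(3R)-5-oxooxolan-3-yl]-5,6-dihydro-2H-pyran-2-ol | OC1O[C@@H]([C@H]2COC(=O)C2)CC=C1
F3 | step 11 | (6R)-6-[(3R)-5-oxooxolan-3-yl]-5,6-dihydro-2H-pyran-2-one | O=C1O[C@@H]([C@H]2COC(=O)C2)CC=C1
F4 | step 11 | (6R)-3,4-dibromo-6-[(3R)-5-oxooxolan-3-yl]oxan-2-one | O=C1O[C@@H]([C@H]2COC(=O)C2)CC(Br)C1Br
F5 | step 11 | (6R)-3-bromo-6-[(3R)-5-oxooxolan-3-yl]-5,6-dihydro-2H-pyran-2-one | O=C1O[C@@H]([C@H]2COC(=O)C2)CC=C1Br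
F6 | step 11 | (2E)-3-methyl-5-(2,6,6-trimethylcyclohex-1-en-1-yl)pent-2-enal | O=C/C=C(C)/CCC1=C(C)CCCC1(C)C
F7 | step 11 | 1,3,3-trimethyl-2-[(3E)-3-methylhexa-3,5-dien-1-yl]cyclohex-1-ene | C=C/C=C(C)/CCC1=C(C)CCCC1(C)C
F8 | step 11 | 9-[(3E)-4-methyl-6-(2,6,6-trimethylcyclohex-1-en-1-yl)hex-3-en-1-yl]-9-borabicyclo[3.3.1]nonane | CC1=C(CC/C(C)=C/CCB2C3CCCC2CCC3)C(C)(C)CCC1
F9 | step 6 | (5E)-1,1-dimethoxy-6-methyl-8-(2,6,6-trimethylcyclohex-1-en-1-yl)oct-5-en-2-one | COC(OC)C(=O)CC/C=C(C)/CCC1=C(C)CCCC1(C)C
F10 | step 6 | 2-[(3E)-7-(dimethoxymethyl)-3-methylnona-3,7-dien-1-yl]-1,3,3-trimethylcyclohex-1-ene | COC(OC)C(=CC)CC/C=C(C)/CCC1=C(C)CCCC1(C)C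
F11 | step 10 | S-ethyl (3R)-5-oxooxolane-3-carbothioate | CCSC(=O)[C@H]1COC(=O)C1
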